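**Retrosynthetic overview**
- Target 10 ⇐ 9 (O–Si cleavage) ⇐ 8 (hydride reduction of two esters) ⇐ 7 (Mizoroki–Heck at C5–Br); the end game only adds the three-carbon side chain and adjusts oxidation level.
- Key disconnection: the bond between the syringyl ipso carbon and C2 of the dihydrofuran ring. 7 ⇐ flat ethyl benzofuran-3-carboxylate 3 + arylboronate 5, by an enantioselective dearomative conjugate arylation with in-flask epimerisation.
- Enabling feature: with the C3 hydroxymethyl carbon raised to an ester, the O1–C2=C3–C(=O) unit of the furan ring is a vinylogous carbonate whose β-carbon is C2. The C3–H of the adduct (α to the ester, benzylic to the benzo ring) is acidic, so cis/trans mixtures converge on the trans isomer.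
- Ring order: both benzene rings are bought; the furan ring is closed first as an aromatic ring (3, from salicylaldehyde 1) and dearomatised in the key step; no ring is formed afterwards.

Key step: step 3

Assumption: 1 and 4 are taken as commercial, and the diene is used as whichever enantiomer delivers the aryl group to the Si face of C2 of 3 (O1 > C3 > H), as the (2R) configuration requires.

Step 1
Reactants: 1 5-bromo-2-hydroxy-3-methoxybenzaldehyde
Product: 3 ethyl 5-bromo-7-methoxy-1-benzofuran-3-carboxylate, via hemiacetal 2 (not isolated)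
Conditions: ethyl diazoacetate (slow addition), HBF4·OEt2 (10 mol %), CH2Cl2, rt; then conc. H2SO4, rt
Reagents that add atoms: ethyl diazoacetate, CCOC(=O)C=[N+]=[N-]
Why: Brønsted acid-catalysed addition of the diazoacetate to the aldehyde with 1,2-aryl shift and loss of N2 (aryl-migration variant of the Roskamp homologation) should give the 3-hydroxy-2-arylacrylate, which closes onto the ortho-phenol as hemiacetal 2 and is dehydrated by H2SO4 to the aromatic furan ring, the electron-rich aryl group migrating readily and Br and OMe being inert.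

Step 2
Reactants: 4 2,6-dimethoxy-4-(4,4,5,5-tetramethyl-1,3,2-dioxaborolan-2-yl)phenol
Product: 5 2-[3,5-dimethoxy-4-(triisopropylsilyloxy)phenyl]-4,4,5,5-tetramethyl-1,3,2-dioxaborolane
Conditions: TIPSOTf, 2,6-lutidine, CH2Cl2, 0 °C to rt
Reagents that add atoms: triisopropylsilyl trifluoromethanesulfonate, CC(C)[Si](OS(=O)(=O)C(F)(F)F)(C(C)C)C(C)C
Why: O-silylation of the hindered phenol with a silyl triflate and a hindered pyridine base should be clean, and the bulky silyl ether flanked by two methoxy groups is expected to resist aqueous base, amine base, palladium and hydride while blocking quinone methide formation until the last step.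

Step 3
Reactants: 3 ethyl 5-bromo-7-methoxy-1-benzofuran-3-carboxylate; 5 2-[3,5-dimethoxy-4-(triisopropylsilyloxy)phenyl]-4,4,5,5-tetramethyl-1,3,2-dioxaborolane
Product: 7 ethyl (2R,3R)-5-bromo-2-[3,5-dimethoxy-4-(triisopropylsilyloxy)phenyl]-7-methoxy-2,3-dihydro-1-benzofuran-3-carboxylate (trans), via cis-ester 6 (not isolated)
Conditions: [RhCl(C2H4)2]2 (2.5 mol %), 2,5-diphenylbicyclo[2.2.2]octa-2,5-diene (5.5 mol %, the enantiomer that gives the 2R adduct), KOH (aq., 0.3 equiv), 1,4-dioxane/H2O 10:1, 60 °C, 5 in excess; crude filtered through silica, then DBU (0.2 equiv), toluene, 40 °C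
Reagents that add atoms: none
Why: Proposed new method: a dearomative, enantioselective Hayashi–Miyaura-type 1,4-addition is proposed, in which hydroxide-assisted transmetalation from 5 gives an aryl complex of monovalent rhodium that binds the C2=C3 bond of the furan ring of 3, inserts it syn (aryl to C2, rhodium to C3 as an oxa-π-allyl enolate stabilised by the ester and the benzo ring) and is released by protonolysis with water, which regenerates the Rh–OH species. The closest known reaction type is the rhodium/chiral diene-catalysed asymmetric conjugate addition of arylboron reagents to enoates, coumarins and chromones (β-aryloxy acceptors with the same O–C=C–C=O pattern), supported by the known dearomative Michael additions at C2 of 3-nitrobenzofurans and by the weak aromatic stabilisation of the furan ring of a benzofuran. No ring is closed in this step; the furan ring is only dearomatised. C2 is set by the chiral diene on rhodium, which has to deliver the aryl group to the Si face of C2, and C3 is set under thermodynamic control, because its hydrogen is α to the ester and benzylic, so that the kinetic protonation mixture (expected to be rich in cis-ester 6) is funnelled by DBU into the trans ester 7 with the two large groups on opposite faces. The step needs 1,4-regioselectivity, secured by the C3 ester that polarises C2; chemoselectivity over the C5–Br bond, secured by the inertness of aryl bromides toward aryl complexes of monovalent rhodium at this temperature; and no rearomatising β-hydride elimination, secured by the syn insertion that leaves the C2–H anti to rhodium. The silyl ether on the phenol blocks opening of the O1–C2 bond through a para-quinone methide, so C2 should not scramble while C3 is equilibrated.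

Step 4
Reactants: 7 ethyl (2R,3R)-5-bromo-2-[3,5-dimethoxy-4-(triisopropylsilyloxy)phenyl]-7-methoxy-2,3-dihydro-1-benzofuran-3-carboxylate
Product: 8 ethyl (2R,3R)-2-[3,5-dimethoxy-4-(triisopropylsilyloxy)phenyl]-5-[(E)-3-ethoxy-3-oxoprop-1-enyl]-7-methoxy-2,3-dihydro-1-benzofuran-3-carboxylate
Conditions: ethyl acrylate, Pd(P(t-Bu)3)2 (3 mol %), Cy2NMe, 1,4-dioxane, 50 °C
Reagents that add atoms: ethyl acrylate, C=CC(=O)OCC
Why: Mizoroki–Heck reaction with a bulky, electron-rich phosphine complex of zerovalent palladium, which should insert into the electron-rich aryl bromide at mild temperature and give the (E)-cinnamate by syn insertion and syn β-hydride elimination, while the trans C2/C3 arrangement is already the thermodynamic one and cannot be eroded by the amine base.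

Step 5
Reactants: 8 ethyl (2R,3R)-2-[3,5-dimethoxy-4-(triisopropylsilyloxy)phenyl]-5-[(E)-3-ethoxy-3-oxoprop-1-enyl]-7-methoxy-2,3-dihydro-1-benzofuran-3-carboxylate
Product: 9 (E)-3-[(2R,3S)-2-[3,5-dimethoxy-4-(triisopropylsilyloxy)phenyl]-3-(hydroxymethyl)-7-methoxy-2,3-dihydro-1-benzofuran-5-yl]prop-2-en-1-ol
Conditions: i-Bu2AlH (excess), CH2Cl2, −78 to −40 °C; aq. potassium sodium tartrate (KNaC4H4O6) work-up
Reagents that add atoms: none
Why: i-Bu2AlH ester reduction should take the saturated ester to the primary alcohol and the enoate by 1,2-addition to the allylic alcohol at low temperature without touching the alkene, the silyl ether or the benzylic C2–O bond; no stereocenter is formed and the C3 descriptor changes from R to S only through the priority change.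

Step 6
Reactants: 9 (E)-3-[(2R,3S)-2-[3,5-dimethoxy-4-(triisopropylsilyloxy)phenyl]-3-(hydroxymethyl)-7-methoxy-2,3-dihydro-1-benzofuran-5-yl]prop-2-en-1-ol
Product: 10 4-[(2R,3S)-3-(hydroxymethyl)-5-[(E)-3-hydroxyprop-1-enyl]-7-methoxy-2,3-dihydro-1-benzofuran-2-yl]-2,6-dimethoxyphenol (CNP0191372.2)
Conditions: n-Bu4NF, AcOH, THF, 0 °C
Reagents that add atoms: none
Why: fluoride-mediated desilylation of the aryl silyl ether, driven by the Si–F bond, with acetic acid buffering the phenoxide so that the dihydrofuran ring should not open through a para-quinone methide and both stereocenters stay untouched.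

**Compound list**
1 | 5-bromo-2-hydroxy-3-methoxybenzaldehyde | COc1cc(Br)cc(C=O)c1O | starting material
2 | ethyl 5-bromo-2-hydroxy-7-methoxy-2,3-dihydro-1-benzofuran-3-carboxylate (hemiacetal, mixture of stereoisomers) | CCOC(=O)C1C(O)Oc2c(OC)cc(Br)cc12 | intermediate
3 | ethyl 5-bromo-7-methoxy-1-benzofuran-3-carboxylate | CCOC(=O)c1coc2c(OC)cc(Br)cc12 | intermediate
4 | 2,6-dimethoxy-4-(4,4,5,5-tetramethyl-1,3,2-dioxaborolan-2-yl)phenol | COc1cc(B2OC(C)(C)C(C)(C)O2)cc(OC)c1O | starting material
5 | 2-[3,5-dimethoxy-4-(triisopropylsilyloxy)phenyl]-4,4,5,5-tetramethyl-1,3,2-dioxaborolane | COc1cc(B2OC(C)(C)C(C)(C)O2)cc(OC)c1O[Si](C(C)C)(C(C)C)C(C)C | intermediate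
6 | ethyl (2R,3S)-5-bromo-2-[3,5-dimethoxy-4-(triisopropylsilyloxy)phenyl]-7-methoxy-2,3-dihydro-1-benzofuran-3-carboxylate (cis) | COc1cc([C@@H]2Oc3c(OC)cc(Br)cc3[C@@H]2C(=O)OCC)cc(OC)c1O[Si](C(C)C)(C(C)C)C(C)C | intermediate
7 | ethyl (2R,3R)-5-bromo-2-[3,5-dimethoxy-4-(triisopropylsilyloxy)phenyl]-7-methoxy-2,3-dihydro-1-benzofuran-3-carboxylate (trans) | COc1cc([C@@H]2Oc3c(OC)cc(Br)cc3[C@H]2C(=O)OCC)cc(OC)c1O[Si](C(C)C)(C(C)C)C(C)C | intermediate
8 | ethyl (2R,3R)-2-[3,5-dimethoxy-4-(triisopropylsilyloxy)phenyl]-5-[(E)-3-ethoxy-3-oxoprop-1-enyl]-7-methoxy-2,3-dihydro-1-benzofuran-3-carboxylate | COc1cc([C@@H]2Oc3c(OC)cc(/C=C/C(=O)OCC)cc3[C@H]2C(=O)OCC)cc(OC)c1O[Si](C(C)C)(C(C)C)C(C)C | intermediate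
9 | (E)-3-[(2R,3S)-2-[3,5-dimethoxy-4-(triisopropylsilyloxy)phenyl]-3-(hydroxymethyl)-7-methoxy-2,3-dihydro-1-benzofuran-5-yl]prop-2-en-1-ol | COc1cc([C@@H]2Oc3c(OC)cc(/C=C/CO)cc3[C@H]2CO)cc(OC)c1O[Si](C(C)C)(C(C)C)C(C)C | intermediate
10 | 4-[(2R,3S)-3-(hydroxymethyl)-5-[(E)-3-hydroxyprop-1-enyl]-7-methoxy-2,3-dihydro-1-benzofuran-2-yl]-2,6-dimethoxyphenol | COc1cc([C@@H]2Oc3c(OC)cc(/C=C/CO)cc3[C@H]2CO)cc(OC)c1O | target

**Step count and risks**
Total step count: 6. Longest linear sequence: 5 steps (steps 1, 3, 4, 5, 6); step 2 is a one-step side branch.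

Steps most likely to fail:

1. Step 3. The aryl–rhodium species may fail to insert the weakly aromatic C2=C3 bond before 5 is lost by protodeboronation, or the facial selectivity at C2 may be poor. The fallback uses known chemistry, sets out from 3 (with 5) and comes back at 9.
   - C2 of 3 is magnesiated with TMPMgCl·LiCl (THF, −40 °C, directed by the ester) and quenched with iodine to give ethyl 5-bromo-2-iodo-7-methoxy-1-benzofuran-3-carboxylate F1.
   - A Suzuki–Miyaura coupling with 5, selective for the C–I bond (Pd(PPh3)4, K2CO3, dioxane/H2O, 50 °C), gives ethyl 5-bromo-2-[3,5-dimethoxy-4-(triisopropylsilyloxy)phenyl]-7-methoxy-1-benzofuran-3-carboxylate F2.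
   - Dissolving-metal conjugate reduction (Mg, MeOH/THF, 0 °C, short contact time to spare the bromide), with transesterification and thermodynamic protonation, gives racemic trans methyl 5-bromo-2-[3,5-dimethoxy-4-(triisopropylsilyloxy)phenyl]-7-methoxy-2,3-dihydro-1-benzofuran-3-carboxylate F3.
   - Preparative chromatography on a chiral stationary phase gives the methyl (2R,3R) ester F4.
   - F4 is taken through the conditions of step 4 to methyl (2R,3R)-2-[3,5-dimethoxy-4-(triisopropylsilyloxy)phenyl]-5-[(E)-3-ethoxy-3-oxoprop-1-enyl]-7-methoxy-2,3-dihydro-1-benzofuran-3-carboxylate F5, and through those of step 5, where both ester alkyl groups are lost, to rejoin the route at 9.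

2. Step 4. Oxidative addition at the electron-rich C5–Br bond may be slow, with protodebromination, and prolonged heating with amine base may erode the C3 center. The fallback moves the cross-coupling ahead of the stereocenters; it sets out from 3 and comes back at 10.
   - 3 is coupled (Suzuki–Miyaura, Pd(dppf)Cl2, K3PO4, THF/H2O, 50 °C) with commercial (E)-tert-butyldimethyl{[3-(4,4,5,5-tetramethyl-1,3,2-dioxaborolan-2-yl)prop-2-en-1-yl]oxy}silane to give ethyl 5-[(E)-3-(tert-butyldimethylsilyloxy)prop-1-enyl]-7-methoxy-1-benzofuran-3-carboxylate F6, whose side chain is not a Michael acceptor.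
   - The conditions of step 3 with 5 should give ethyl (2R,3R)-5-[(E)-3-(tert-butyldimethylsilyloxy)prop-1-enyl]-2-[3,5-dimethoxy-4-(triisopropylsilyloxy)phenyl]-7-methoxy-2,3-dihydro-1-benzofuran-3-carboxylate F7.
   - i-Bu2AlH reduction gives [(2R,3S)-5-[(E)-3-(tert-butyldimethylsilyloxy)prop-1-enyl]-2-[3,5-dimethoxy-4-(triisopropylsilyloxy)phenyl]-7-methoxy-2,3-dihydro-1-benzofuran-3-yl]methanol F8.
   - n-Bu4NF/AcOH removes both silyl groups and gives 10.

3. Step 5. Reducing two esters of different reactivity in one operation with a large excess of hydride may be unselective (conjugate reduction of the cinnamate, partial reduction). The fallback separates the two events; it sets out from 7 and comes back at 9.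
   - The single saturated ester of 7 is reduced first (LiBH4, THF/MeOH, 0 °C) to [(2R,3S)-5-bromo-2-[3,5-dimethoxy-4-(triisopropylsilyloxy)phenyl]-7-methoxy-2,3-dihydro-1-benzofuran-3-yl]methanol F9, which no longer has an acidic C3–H.
   - A Suzuki–Miyaura coupling of F9 with (E)-3-(4,4,5,5-tetramethyl-1,3,2-dioxaborolan-2-yl)prop-2-en-1-ol (Pd(dppf)Cl2, K3PO4, THF/H2O, 50 °C) installs the allylic alcohol at its final oxidation level and gives 9.

**Further compounds**
F1 | step 3 | ethyl 5-bromo-2-iodo-7-methoxy-1-benzofuran-3-carboxylate | CCOC(=O)c1c(I)oc2c(OC)cc(Br)cc12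
F2 | step 3 | ethyl 5-bromo-2-[3,5-dimethoxy-4-(triisopropylsilyloxy)phenyl]-7-methoxy-1-benzofuran-3-carboxylate | CCOC(=O)c1c(-c2cc(OC)c(O[Si](C(C)C)(C(C)C)C(C)C)c(OC)c2)oc2c(OC)cc(Br)cc12
F3 | step 3 | racemic trans methyl 5-bromo-2-[3,5-dimethoxy-4-(triisopropylsilyloxy)phenyl]-7-methoxy-2,3-dihydro-1-benzofuran-3-carboxylate (both enantiomers) | COc1cc([C@@H]2Oc3c(OC)cc(Br)cc3[C@H]2C(=O)OC)cc(OC)c1O[Si](C(C)C)(C(C)C)C(C)C.COc1cc([C@H]2Oc3c(OC)cc(Br)cc3[C@@H]2C(=O)OC)cc(OC)c1O[Si](C(C)C)(C(C)C)C(C)C
F4 | step 3 | methyl (2R,3R)-5-bromo-2-[3,5-dimethoxy-4-(triisopropylsilyloxy)phenyl]-7-methoxy-2,3-dihydro-1-benzofuran-3-carboxylate | COc1cc([C@@H]2Oc3c(OC)cc(Br)cc3[C@H]2C(=O)OC)cc(OC)c1O[Si](C(C)C)(C(C)C)C(C)C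
F5 | step 3 | methyl (2R,3R)-2-[3,5-dimethoxy-4-(triisopropylsilyloxy)phenyl]-5-[(E)-3-ethoxy-3-oxoprop-1-enyl]-7-methoxy-2,3-dihydro-1-benzofuran-3-carboxylate | COc1cc([C@@H]2Oc3c(OC)cc(/C=C/C(=O)OCC)cc3[C@H]2C(=O)OC)cc(OC)c1O[Si](C(C)C)(C(C)C)C(C)C
F6 | step 4 | ethyl 5-[(E)-3-(tert-butyldimethylsilyloxy)prop-1-enyl]-7-methoxy-1-benzofuran-3-carboxylate | CCOC(=O)c1coc2c(OC)cc(/C=C/CO[Si](C)(C)C(C)(C)C)cc12
F7 | step 4 | ethyl (2R,3R)-5-[(E)-3-(tert-butyldimethylsilyloxy)prop-1-enyl]-2-[3,5-dimethoxy-4-(triisopropylsilyloxy)phenyl]-7-methoxy-2,3-dihydro-1-benzofuran-3-carboxylate | COc1cc([C@@H]2Oc3c(OC)cc(/C=C/CO[Si](C)(C)C(C)(C)C)cc3[C@H]2C(=O)OCC)cc(OC)c1O[Si](C(C)C)(C(C)C)C(C)C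
F8 | step 4 | [(2R,3S)-5-[(E)-3-(tert-butyldimethylsilyloxy)prop-1-enyl]-2-[3,5-dimethoxy-4-(triisopropylsilyloxy)phenyl]-7-methoxy-2,3-dihydro-1-benzofuran-3-yl]methanol | COc1cc([C@@H]2Oc3c(OC)cc(/C=C/CO[Si](C)(C)C(C)(C)C)cc3[C@H]2CO)cc(OC)c1O[Si](C(C)C)(C(C)C)C(C)C
F9 | step 5 | [(2R,3S)-5-bromo-2-[3,5-dimethoxy-4-(triisopropylsilyloxy)phenyl]-7-methoxy-2,3-dihydro-1-benzofuran-3-yl]methanol | COc1cc([C@@H]2Oc3c(OC)cc(Br)cc3[C@H]2CO)cc(OC)c1O[Si](C(C)C)(C(C)C)C(C)C
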